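**Plan**

- Retrosynthesis: remove the phenol silyl group, the C9 acetate and the C6 aroyl ester; cut C8–C9 (cycloheptene, iodoalkene plus aldehyde); cut the C4–isopropyl bond (back to a cyclopentanone); then cut C5–C6 and C1–C10 in one operation, back to 3-methylcyclopent-2-en-1-one.
- Forward: the five-membered ring is bought as the enone. One three-component step hangs both arms on it (a 1-silylvinyl group at C1 for C10/C9, a butynyl carbinol at C5 for C6–C8). Isopropyl then adds to C4, the alkyne becomes the Z iodoalkene, the vinyl becomes the C9 aldehyde, and the seven-membered ring closes last at C8–C9.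
- Enabling feature: in the five-membered ring (C1–C5) the methyl-bearing quaternary C1 sits next to C5, the two bonds by which they enter the seven-membered ring (C1–C10, C5–C6) lie on opposite faces, and oxygenated C4 flanks C5. This is the β-carbon, α-carbon and carbonyl pattern of a cyclopentenone after conjugate addition and trans α-trapping.
- Stereochemistry: C1 from the chiral copper–carbene catalyst; C5 from aldehyde approach anti to the silylvinyl group; C6 from the closed aldol transition state (anti aldol); C4 from isopropyl attack anti to the C5 side chain; C9 from the chair-like ring closure.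

Key step: step 3

Assumption (numbering): atoms are numbered C1 (angular-methyl carbon), C2, C3, C4 (isopropyl carbinol), C5 (ring-fusion CH), C6 (aroyloxy CH), C7=C8(Me), C9 (acetoxy CH), C10 (CH2) throughout.

Assumption (catalyst): L is the sulfonate-bearing carbene 3-(2,6-diisopropylphenyl)-4,5-diphenyl-1-(2-sulfonatophenyl)imidazolin-2-ylidene, used as its dimeric silver complex Ag2L2 in the antipode that gives the 3S ketone 8; both antipodes derive from commercial 1,2-diphenylethylenediamine.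

**Route**

Step 1
Reactants: 1 ethynyltrimethylsilane; 2 diisobutylaluminium hydride
Product: 3 diisobutyl[1-(trimethylsilyl)ethenyl]aluminium (kept as a stock solution)
Conditions: iBu2AlH (1.0 equiv), hexanes/THF, 55 °C, 2 h
Reagents that add atoms: none
Why: Hydroalumination of a silylalkyne places aluminium on the silicon-bearing carbon, so the 1-silylvinyl alane should form regioselectively.

Step 2
Reactants: 4 but-2-yn-1-ol
Product: 5 but-2-ynal (kept as a dried, titrated CH2Cl2 solution)
Conditions: activated MnO2 (15 equiv), CH2Cl2, rt; filtration; 4 Å sieves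
Reagents that add atoms: none
Why: Manganese dioxide oxidation of a propargylic alcohol should stop cleanly at the ynal, and the volatile aldehyde is never concentrated.

Step 3
Reactants: 6 3-methylcyclopent-2-en-1-one; 3 diisobutyl[1-(trimethylsilyl)ethenyl]aluminium; 5 but-2-ynal
Product: 8 (2S,3S)-2-[(1R)-1-hydroxybut-2-yn-1-yl]-3-methyl-3-[1-(trimethylsilyl)ethenyl]cyclopentan-1-one, via diisobutylaluminium enolate 7 (not isolated)
Conditions: Cu(OTf)2 (5 mol %), Ag2L2 (2.5 mol %), 3 (1.5 equiv), THF, −78 °C; then 5 (3 equiv), −78 → −40 °C; aq. potassium sodium tartrate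
Reagents that add atoms: none
Why: The alane transmetalates to the copper–carbene complex, which delivers the 1-silylvinyl group to the β-carbon of 6 and leaves the diisobutylaluminium enolate 7 with its double bond fixed between C4 and C5; this enolate then adds to the carbonyl of 5 through a six-membered aluminium-bridged chair. The closest known reaction type is the copper–carbene-catalysed enantioselective conjugate addition of silyl-substituted vinylaluminium reagents to β-substituted cyclic enones, joined to the aldol trapping of a conjugate-addition aluminium enolate (three-component Michael–aldol coupling). No ring is closed; two skeletal bonds (C1–C10 and C5–C6) and three stereocentres are formed. C1 is fixed by the chiral carbene ligand on copper, C5 by approach of the aldehyde to the enolate face opposite the bulky 1-(trimethylsilyl)vinyl group (methyl being the smaller neighbour), and C6 by the chair transition state of the ring-locked E enolate with the slim propynyl group equatorial, which corresponds to the anti aldol (6R at this stage). The step needs transfer of the vinyl and not an isobutyl group, reaction at C5 and not C3, and 1,2-addition to the ynal: sp2 groups migrate preferentially from mixed alanes, the enolate is born regiospecifically and is trapped below −40 °C before proton exchange, and the hard aluminium enolate should attack the aldehyde carbon rather than the alkyne terminus.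

Step 4
Reactants: 8 (2S,3S)-2-[(1R)-1-hydroxybut-2-yn-1-yl]-3-methyl-3-[1-(trimethylsilyl)ethenyl]cyclopentan-1-one
Product: 9 (2S,3S)-2-[(1R)-1-{[tert-butyl(diphenyl)silyl]oxy}but-2-yn-1-yl]-3-methyl-3-[1-(trimethylsilyl)ethenyl]cyclopentan-1-one
Conditions: tert-butyl(chloro)diphenylsilane, imidazole, DMAP (cat.), DMF, rt → 40 °C
Reagents that add atoms: tert-butyl(chloro)diphenylsilane, CC(C)(C)[Si](Cl)(c1ccccc1)c1ccccc1
Why: Silylation of the slim propargylic alcohol blocks retro-aldol and β-elimination, and this silyl ether is chosen because it should survive the trifluoroacetic acid of step 5.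

Step 5
Reactants: 9 (2S,3S)-2-[(1R)-1-{[tert-butyl(diphenyl)silyl]oxy}but-2-yn-1-yl]-3-methyl-3-[1-(trimethylsilyl)ethenyl]cyclopentan-1-one
Product: 10 (2S,3R)-2-[(1R)-1-{[tert-butyl(diphenyl)silyl]oxy}but-2-yn-1-yl]-3-ethenyl-3-methylcyclopentan-1-one
Conditions: CF3CO2H (5 equiv), CHCl3, rt
Reagents that add atoms: none
Why: Protodesilylation of the vinylsilane (ipso protonation to a β-silyl-stabilised cation, then loss of silicon) should leave the plain vinyl group, with the ketone, alkyne and silyl ether untouched.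

Step 6
Reactants: 10 (2S,3R)-2-[(1R)-1-{[tert-butyl(diphenyl)silyl]oxy}but-2-yn-1-yl]-3-ethenyl-3-methylcyclopentan-1-one
Product: 11 (1R,2S,3R)-2-[(1R)-1-{[tert-butyl(diphenyl)silyl]oxy}but-2-yn-1-yl]-3-ethenyl-3-methyl-1-(propan-2-yl)cyclopentan-1-ol
Conditions: iPrMgCl, anhydrous CeCl3, THF, −78 → 0 °C
Reagents that add atoms: isopropylmagnesium chloride, CC(C)[Mg]Cl
Why: Organocerium 1,2-addition (Imamoto conditions) suppresses enolisation and β-hydride reduction, and attack on the ketone face opposite the large neighbouring C5 side chain should give the 4R carbinol.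

Step 7
Reactants: 11 (1R,2S,3R)-2-[(1R)-1-{[tert-butyl(diphenyl)silyl]oxy}but-2-yn-1-yl]-3-ethenyl-3-methyl-1-(propan-2-yl)cyclopentan-1-ol
Product: 12 (1R,2S,3R)-3-ethenyl-2-[(1R)-1-hydroxybut-2-yn-1-yl]-3-methyl-1-(propan-2-yl)cyclopentan-1-ol
Conditions: Bu4NF, THF, rt → 45 °C
Reagents that add atoms: none
Why: Fluoride cleavage of the silyl ether frees the propargylic hydroxyl that must direct the next step.

Step 8
Reactants: 12 (1R,2S,3R)-3-ethenyl-2-[(1R)-1-hydroxybut-2-yn-1-yl]-3-methyl-1-(propan-2-yl)cyclopentan-1-ol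
Product: 14 (1R,2S,3R)-3-ethenyl-2-[(1R,2Z)-1-hydroxy-3-iodobut-2-en-1-yl]-3-methyl-1-(propan-2-yl)cyclopentan-1-ol, via cyclic alkenylalanate 13 (not isolated)
Conditions: NaAlH2(OCH2CH2OMe)2 (4 equiv), THF, 0 °C → rt; EtOAc; then I2, THF, −78 → 0 °C
Reagents that add atoms: iodine, II
Why: Alkoxide-directed trans-hydroalumination of the propargylic alcohol puts hydride on C7 and aluminium on C8 within a five-membered oxaluminacycle, and iodinolysis with retention should give the Z iodoalkene while the isolated vinyl group stays inert.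

Step 9
Reactants: 15 4-hydroxybenzoic acid
Product: 17 4-{[tri(propan-2-yl)silyl]oxy}benzoic acid, via bis-silylated silyl ester 16 (not isolated)
Conditions: iPr3SiCl (2.3 equiv), imidazole, DMF, rt; then K2CO3, THF/MeOH/H2O, rt; citric acid work-up
Reagents that add atoms: chlorotri(propan-2-yl)silane, CC(C)[Si](Cl)(C(C)C)C(C)C
Why: Exhaustive silylation followed by selective hydrolysis of the much more labile silyl ester should leave the phenol protected and the acid free.

Step 10
Reactants: 14 (1R,2S,3R)-3-ethenyl-2-[(1R,2Z)-1-hydroxy-3-iodobut-2-en-1-yl]-3-methyl-1-(propan-2-yl)cyclopentan-1-ol; 17 4-{[tri(propan-2-yl)silyl]oxy}benzoic acid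
Product: 18 (1R,2Z)-1-[(1S,2R,5R)-2-ethenyl-5-hydroxy-2-methyl-5-(propan-2-yl)cyclopentyl]-3-iodobut-2-en-1-yl 4-{[tri(propan-2-yl)silyl]oxy}benzoate
Conditions: N,N'-diisopropylcarbodiimide, DMAP, CH2Cl2, 0 °C → rt
Reagents that add atoms: none
Why: Steglich esterification acylates the secondary allylic hydroxyl with retention at C6, the hindered tertiary C4 hydroxyl being unreactive.

Step 11
Reactants: 18 (1R,2Z)-1-[(1S,2R,5R)-2-ethenyl-5-hydroxy-2-methyl-5-(propan-2-yl)cyclopentyl]-3-iodobut-2-en-1-yl 4-{[tri(propan-2-yl)silyl]oxy}benzoate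
Product: 20 (1R,2Z)-1-[(1S,2R,5R)-2-hydroxy-5-(2-hydroxyethyl)-5-methyl-2-(propan-2-yl)cyclopentyl]-3-iodobut-2-en-1-yl 4-{[tri(propan-2-yl)silyl]oxy}benzoate, via B-alkyl-9-borabicyclononane 19 (not isolated)
Conditions: 9-borabicyclo[3.3.1]nonane (3 equiv), THF, 0 °C → rt; then NaBO3·4H2O, THF/H2O, rt
Reagents that add atoms: sodium perborate, [Na+].[Na+].O[B-]1(O)OO[B-](O)(O)OO1
Why: Anti-Markovnikov hydroboration–oxidation with the bulky dialkylborane should take the monosubstituted vinyl group in preference to the trisubstituted iodoalkene and the esters, and perborate is mild enough for the aryl silyl ether.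

Step 12
Reactants: 20 (1R,2Z)-1-[(1S,2R,5R)-2-hydroxy-5-(2-hydroxyethyl)-5-methyl-2-(propan-2-yl)cyclopentyl]-3-iodobut-2-en-1-yl 4-{[tri(propan-2-yl)silyl]oxy}benzoate
Product: 21 (1R,2Z)-1-[(1S,2R,5R)-2-hydroxy-5-methyl-5-(2-oxoethyl)-2-(propan-2-yl)cyclopentyl]-3-iodobut-2-en-1-yl 4-{[tri(propan-2-yl)silyl]oxy}benzoate
Conditions: Dess–Martin periodinane, NaHCO3, CH2Cl2, 0 °C → rt
Reagents that add atoms: none
Why: Dess–Martin oxidation converts the primary alcohol to the aldehyde under buffered conditions; the tertiary alcohol cannot be oxidised and cannot form a lactol because it is trans to the aldehyde arm.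

Step 13
Reactants: 21 (1R,2Z)-1-[(1S,2R,5R)-2-hydroxy-5-methyl-5-(2-oxoethyl)-2-(propan-2-yl)cyclopentyl]-3-iodobut-2-en-1-yl 4-{[tri(propan-2-yl)silyl]oxy}benzoate
Product: 22 (3R,3aS,4S,7S,8aR)-3,7-dihydroxy-6,8a-dimethyl-3-(propan-2-yl)-1,2,3,3a,4,7,8,8a-octahydroazulen-4-yl 4-{[tri(propan-2-yl)silyl]oxy}benzoate
Conditions: CrCl2 (8 equiv), NiCl2 (2 mol %), degassed DMF, rt, 0.005 M
Reagents that add atoms: none
Why: In this intramolecular Nozaki–Hiyama–Kishi reaction zerovalent nickel inserts into the C–I bond, the alkenyl group passes to trivalent chromium with retention of the Z geometry and adds to the aldehyde to close the seven-membered ring at C8–C9; a chair-like closure with the chromium-bound oxygen pseudoequatorial, away from the axial C1 methyl, should favour the 9S alcohol.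

Step 14
Reactants: 22 (3R,3aS,4S,7S,8aR)-3,7-dihydroxy-6,8a-dimethyl-3-(propan-2-yl)-1,2,3,3a,4,7,8,8a-octahydroazulen-4-yl 4-{[tri(propan-2-yl)silyl]oxy}benzoate
Product: 23 (3R,3aS,4S,7S,8aR)-7-acetoxy-3-hydroxy-6,8a-dimethyl-3-(propan-2-yl)-1,2,3,3a,4,7,8,8a-octahydroazulen-4-yl 4-{[tri(propan-2-yl)silyl]oxy}benzoate
Conditions: Ac2O, pyridine, DMAP (cat.), CH2Cl2, 0 °C
Reagents that add atoms: acetic anhydride, CC(=O)OC(C)=O
Why: DMAP-catalysed acetylation takes the secondary allylic C9 hydroxyl and leaves the hindered tertiary C4 hydroxyl free.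

Step 15
Reactants: 23 (3R,3aS,4S,7S,8aR)-7-acetoxy-3-hydroxy-6,8a-dimethyl-3-(propan-2-yl)-1,2,3,3a,4,7,8,8a-octahydroazulen-4-yl 4-{[tri(propan-2-yl)silyl]oxy}benzoate
Product: 24 (3R,3aS,4S,7S,8aR)-7-acetoxy-3-hydroxy-6,8a-dimethyl-3-(propan-2-yl)-1,2,3,3a,4,7,8,8a-octahydroazulen-4-yl 4-hydroxybenzoate
Conditions: Bu4NF, AcOH (1:1), THF, 0 °C
Reagents that add atoms: none
Why: Buffered fluoride desilylation of the electron-poor aryl silyl ether is fast and should spare the acetate and the benzoate.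

**Compound list**

1 | ethynyltrimethylsilane | C#C[Si](C)(C)C | starting material
2 | diisobutylaluminium hydride | CC(C)C[AlH]CC(C)C | starting material
3 | diisobutyl[1-(trimethylsilyl)ethenyl]aluminium | C=C([Si](C)(C)C)[Al](CC(C)C)CC(C)C | intermediate
4 | but-2-yn-1-ol | CC#CCO | starting material
5 | but-2-ynal | CC#CC=O | intermediate
6 | 3-methylcyclopent-2-en-1-one | CC1=CC(=O)CC1 | starting material
7 | diisobutylaluminium (3S)-3-methyl-3-[1-(trimethylsilyl)ethenyl]cyclopent-1-en-1-olate | C=C([Si](C)(C)C)[C@@]1(C)CCC(O[Al](CC(C)C)CC(C)C)=C1 | intermediate (not isolated)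
8 | (2S,3S)-2-[(1R)-1-hydroxybut-2-yn-1-yl]-3-methyl-3-[1-(trimethylsilyl)ethenyl]cyclopentan-1-one | C=C([Si](C)(C)C)[C@@]1(C)CCC(=O)[C@@H]1[C@@H](O)C#CC | intermediate
9 | (2S,3S)-2-[(1R)-1-{[tert-butyl(diphenyl)silyl]oxy}but-2-yn-1-yl]-3-methyl-3-[1-(trimethylsilyl)ethenyl]cyclopentan-1-one | C=C([Si](C)(C)C)[C@@]1(C)CCC(=O)[C@@H]1[C@@H](O[Si](c1ccccc1)(c1ccccc1)C(C)(C)C)C#CC | intermediate
10 | (2S,3R)-2-[(1R)-1-{[tert-butyl(diphenyl)silyl]oxy}but-2-yn-1-yl]-3-ethenyl-3-methylcyclopentan-1-one | C=C[C@@]1(C)CCC(=O)[C@@H]1[C@@H](O[Si](c1ccccc1)(c1ccccc1)C(C)(C)C)C#CC | intermediate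
11 | (1R,2S,3R)-2-[(1R)-1-{[tert-butyl(diphenyl)silyl]oxy}but-2-yn-1-yl]-3-ethenyl-3-methyl-1-(propan-2-yl)cyclopentan-1-ol | C=C[C@@]1(C)CC[C@@](O)(C(C)C)[C@@H]1[C@@H](O[Si](c1ccccc1)(c1ccccc1)C(C)(C)C)C#CC | intermediate
12 | (1R,2S,3R)-3-ethenyl-2-[(1R)-1-hydroxybut-2-yn-1-yl]-3-methyl-1-(propan-2-yl)cyclopentan-1-ol | C=C[C@@]1(C)CC[C@@](O)(C(C)C)[C@@H]1[C@@H](O)C#CC | intermediate
13 | sodium alkenylalanate of 12: five-membered 1,2-oxaluminacycle through O6, C6, C7=C8 and aluminium, with two 2-methoxyethoxy groups on aluminium (C4 hydroxyl drawn free; in the flask it is carried as an aluminium alkoxide) | C=C[C@@]1(C)CC[C@@](O)(C(C)C)[C@@H]1[C@H]1O[Al-](OCCOC)(OCCOC)C(C)=C1.[Na+] | intermediate (not isolated)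
14 | (1R,2S,3R)-3-ethenyl-2-[(1R,2Z)-1-hydroxy-3-iodobut-2-en-1-yl]-3-methyl-1-(propan-2-yl)cyclopentan-1-ol | C=C[C@@]1(C)CC[C@@](O)(C(C)C)[C@@H]1[C@@H](O)/C=C(/C)I | intermediate
15 | 4-hydroxybenzoic acid | OC(=O)c1ccc(O)cc1 | starting material
16 | tri(propan-2-yl)silyl 4-{[tri(propan-2-yl)silyl]oxy}benzoate | CC(C)[Si](C(C)C)(C(C)C)Oc1ccc(cc1)C(=O)O[Si](C(C)C)(C(C)C)C(C)C | intermediate (not isolated)
17 | 4-{[tri(propan-2-yl)silyl]oxy}benzoic acid | CC(C)[Si](C(C)C)(C(C)C)Oc1ccc(cc1)C(=O)O | intermediate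
18 | (1R,2Z)-1-[(1S,2R,5R)-2-ethenyl-5-hydroxy-2-methyl-5-(propan-2-yl)cyclopentyl]-3-iodobut-2-en-1-yl 4-{[tri(propan-2-yl)silyl]oxy}benzoate | C=C[C@@]1(C)CC[C@@](O)(C(C)C)[C@@H]1[C@@H](OC(=O)c1ccc(O[Si](C(C)C)(C(C)C)C(C)C)cc1)/C=C(/C)I | intermediate
19 | 9-borabicyclo[3.3.1]nonane adduct of 18, boron on the terminal carbon of the former vinyl group (C9) | C(CB1C2CCCC1CCC2)[C@@]1(C)CC[C@@](O)(C(C)C)[C@@H]1[C@@H](OC(=O)c1ccc(O[Si](C(C)C)(C(C)C)C(C)C)cc1)/C=C(/C)I | intermediate (not isolated)
20 | (1R,2Z)-1-[(1S,2R,5R)-2-hydroxy-5-(2-hydroxyethyl)-5-methyl-2-(propan-2-yl)cyclopentyl]-3-iodobut-2-en-1-yl 4-{[tri(propan-2-yl)silyl]oxy}benzoate | OCC[C@@]1(C)CC[C@@](O)(C(C)C)[C@@H]1[C@@H](OC(=O)c1ccc(O[Si](C(C)C)(C(C)C)C(C)C)cc1)/C=C(/C)I | intermediate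
21 | (1R,2Z)-1-[(1S,2R,5R)-2-hydroxy-5-methyl-5-(2-oxoethyl)-2-(propan-2-yl)cyclopentyl]-3-iodobut-2-en-1-yl 4-{[tri(propan-2-yl)silyl]oxy}benzoate | O=CC[C@@]1(C)CC[C@@](O)(C(C)C)[C@@H]1[C@@H](OC(=O)c1ccc(O[Si](C(C)C)(C(C)C)C(C)C)cc1)/C=C(/C)I | intermediate
22 | (3R,3aS,4S,7S,8aR)-3,7-dihydroxy-6,8a-dimethyl-3-(propan-2-yl)-1,2,3,3a,4,7,8,8a-octahydroazulen-4-yl 4-{[tri(propan-2-yl)silyl]oxy}benzoate | O[C@H]1C[C@@]2(C)CC[C@@](O)(C(C)C)[C@@H]2[C@@H](OC(=O)c2ccc(O[Si](C(C)C)(C(C)C)C(C)C)cc2)C=C1C | intermediate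
23 | (3R,3aS,4S,7S,8aR)-7-acetoxy-3-hydroxy-6,8a-dimethyl-3-(propan-2-yl)-1,2,3,3a,4,7,8,8a-octahydroazulen-4-yl 4-{[tri(propan-2-yl)silyl]oxy}benzoate | CC(=O)O[C@H]1C[C@@]2(C)CC[C@@](O)(C(C)C)[C@@H]2[C@@H](OC(=O)c2ccc(O[Si](C(C)C)(C(C)C)C(C)C)cc2)C=C1C | intermediate
24 | (3R,3aS,4S,7S,8aR)-7-acetoxy-3-hydroxy-6,8a-dimethyl-3-(propan-2-yl)-1,2,3,3a,4,7,8,8a-octahydroazulen-4-yl 4-hydroxybenzoate | CC(=O)O[C@H]1C[C@@]2(C)CC[C@@](O)(C(C)C)[C@@H]2[C@@H](OC(=O)c2ccc(O)cc2)C=C1C | target

**Step count**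

Total: 15 steps. Longest linear sequence: 13 steps (steps 1, 3–8 and 10–15, from ethynyltrimethylsilane to 24).

**Steps most likely to fail**

Step 3. The aluminium enolate may add to the ynal too slowly, so that aldehyde reduction by isobutyl hydride transfer competes and the diastereoselection at C6 erodes. The fallback separates the two bond formations. Starting from 6 and 3, the conjugate addition is run alone and the enolate 7 is quenched with trimethylsilyl triflate to give trimethyl{[(3S)-3-methyl-3-[1-(trimethylsilyl)ethenyl]cyclopent-1-en-1-yl]oxy}silane F1. MeLi in THF at 0 °C cleaves this to the regiodefined lithium (3S)-3-methyl-3-[1-(trimethylsilyl)ethenyl]cyclopent-1-en-1-olate F2, which should add to 5 at −78 °C through the same closed transition state. The fallback rejoins the route at 8.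

Step 13. Facial selectivity at C9 may be poor during the seven-membered closure, giving both carbinol epimers. The fallback replaces substrate control by reagent control. Starting from 22 as the epimer mixture, the allylic alcohol is oxidised (MnO2 or Dess–Martin periodinane) to (3R,3aS,4S,8aR)-3-hydroxy-6,8a-dimethyl-7-oxo-3-(propan-2-yl)-1,2,3,3a,4,7,8,8a-octahydroazulen-4-yl 4-{[tri(propan-2-yl)silyl]oxy}benzoate F3. This α-methyl enone is then reduced with (R)-2-methyl-CBS-oxazaborolidine and catecholborane at −78 °C, the alkenyl side acting as the large group, to return the 9S alcohol 22.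

Step 6. Enolisation toward C3 or hydride transfer may outrun addition of the branched nucleophile to the crowded ketone, and the silyl ether may give insufficient facial bias. The fallback switches to chelation control on the unprotected aldol. Starting from 10, the silyl ether is removed with HF·pyridine in THF to give (2S,3R)-3-ethenyl-2-[(1R)-1-hydroxybut-2-yn-1-yl]-3-methylcyclopentan-1-one F4. Excess iPrMgCl/CeCl3 at −78 °C then forms the C6 alkoxide, which ties up the ketone in a six-membered chelate, so the isopropyl group should enter from the open face opposite the C5–C6 bond. This gives 12 directly and bypasses 11.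

**Further compounds**

F1 | step 3 | trimethyl{[(3S)-3-methyl-3-[1-(trimethylsilyl)ethenyl]cyclopent-1-en-1-yl]oxy}silane | C=C([Si](C)(C)C)[C@@]1(C)CCC(O[Si](C)(C)C)=C1
F2 | step 3 | lithium (3S)-3-methyl-3-[1-(trimethylsilyl)ethenyl]cyclopent-1-en-1-olate | C=C([Si](C)(C)C)[C@@]1(C)CCC(O[Li])=C1
F3 | step 13 | (3R,3aS,4S,8aR)-3-hydroxy-6,8a-dimethyl-7-oxo-3-(propan-2-yl)-1,2,3,3a,4,7,8,8a-octahydroazulen-4-yl 4-{[tri(propan-2-yl)silyl]oxy}benzoate | O=C1C[C@@]2(C)CC[C@@](O)(C(C)C)[C@@H]2[C@@H](OC(=O)c2ccc(O[Si](C(C)C)(C(C)C)C(C)C)cc2)C=C1C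
F4 | step 6 | (2S,3R)-3-ethenyl-2-[(1R)-1-hydroxybut-2-yn-1-yl]-3-methylcyclopentan-1-one | C=C[C@@]1(C)CCC(=O)[C@@H]1[C@@H](O)C#CC
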